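The two flavan halves share ring A and the (2R,3R) pattern, so the molecule is grown in both directions from a biaryl made of the two B rings. The central disconnection is C3–C4 of each pyran ring C: C4 is a bare benzylic CH2 on ring A and C3 the carbinol carbon, the retron of a C3=C4 alkene. A double ring-closing metathesis closes both pyran rings, that of the epigallocatechin half included, as 2H-chromenes. Its precursor is an open tetraene whose two C2 stereocentres, set by iridium-catalysed allylic etherification, each carry a vinyl group opposite an ortho-vinyl group on ring A. Hydroboration, oxidation and hydride reduction then install the cis C3 hydroxyls.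

Key step: step 10

Assumption: the target structure fixes four carbon stereocentres (2R,3R in each flavan half) and leaves the sense of the biaryl axis open. The route sets the four centres and carries the axis as it forms; if both atropisomers are present they are separated by chromatography at compound 18.

Flavan numbering (O1, C2, C3, C4, C4a, C5–C8, C8a) is used for both halves. Ring A is the phloroglucinol ring, ring B the catechol or pyrogallol ring, and ring C the pyran ring. From step 3 on, every operation acts on both arms of the biaryl at once.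

Step 1
Reactants: 1 3,4-bis(benzyloxy)benzaldehyde
Product: 2 2-bromo-4,5-bis(benzyloxy)benzaldehyde
Conditions: Br2, NaOAc, AcOH, rt
Reagents that add atoms: bromine, BrBr
Why: Electrophilic aromatic bromination should go to C6 of the aldehyde (para to the 3-benzyloxy group and ortho to the formyl group), the most activated unhindered position, as with veratraldehyde.

Step 2
Reactants: 3 3,4,5-tris(benzyloxy)benzaldehyde
Product: 4 2-bromo-3,4,5-tris(benzyloxy)benzaldehyde
Conditions: NBS, MeCN, rt
Reagents that add atoms: N-bromosuccinimide, O=C1CCC(=O)N1Br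
Why: Electrophilic aromatic bromination can only take one of the two equivalent free positions, each ortho to one alkoxy group and para to another, so a single regioisomer should form.

Step 3
Reactants: 2 2-bromo-4,5-bis(benzyloxy)benzaldehyde; 4 2-bromo-3,4,5-tris(benzyloxy)benzaldehyde
Product: 6 biaryl dialdehyde 4,4',5,5',6-pentakis(benzyloxy)biphenyl-2,2'-dicarbaldehyde, via pinacol boronate 5 (not isolated)
Conditions: 2, B2pin2, KOAc, PdCl2(dppf), dioxane, 90 °C; then 4, Pd(OAc)2, SPhos, aq. K3PO4, 90 °C
Reagents that add atoms: bis(pinacolato)diboron, CC1(C)OB(OC1(C)C)B1OC(C)(C)C(C)(C)O1 (its boryl group enters 5 and leaves again in the coupling; no reagent atom remains in 6)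
Why: Miyaura borylation of the less hindered bromide followed by Suzuki–Miyaura coupling in the same flask, with the doubly ortho-substituted bromide 4 as electrophile and a dialkylbiarylphosphine suited to tri-ortho-substituted biaryls; both formyl groups are inert to these conditions.

Step 4
Reactants: 6 biaryl dialdehyde
Product: 7 diethyl (2E,2'E)-3,3'-[4,4',5,5',6-pentakis(benzyloxy)biphenyl-2,2'-diyl]bis(prop-2-enoate)
Conditions: triethyl phosphonoacetate, NaH, THF, 0 °C to rt
Reagents that add atoms: triethyl phosphonoacetate, CCOC(=O)CP(=O)(OCC)OCC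
Why: Horner–Wadsworth–Emmons olefination with a stabilised phosphonate should give the E-enoate on each arm.

Step 5
Reactants: 7 bis(enoate)
Product: 8 (2E,2'E)-3,3'-[4,4',5,5',6-pentakis(benzyloxy)biphenyl-2,2'-diyl]bis(prop-2-en-1-ol)
Conditions: iBu2AlH, CH2Cl2, −78 °C; aq. sodium potassium tartrate
Reagents that add atoms: none
Why: 1,2-Reduction of the conjugated esters by the aluminium hydride should give the allylic alcohols without touching the alkenes or the benzyl ethers.

Step 6
Reactants: 8 bis(allylic alcohol)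
Product: 9 bis(methyl carbonate) of 8
Conditions: ClCO2Me, pyridine, CH2Cl2, 0 °C
Reagents that add atoms: methyl chloroformate, COC(=O)Cl
Why: Acylation of the primary allylic alcohols gives the linear allylic carbonates that serve as the ionisable partners for iridium catalysis.

Step 7
Reactants: 10 2,4,6-trihydroxybenzaldehyde
Product: 11 2,4-bis(benzyloxy)-6-hydroxybenzaldehyde
Conditions: BnBr (2 equiv), K2CO3, DMF, rt
Reagents that add atoms: benzyl bromide, BrCc1ccccc1
Why: Williamson etherification should stop at the dibenzyl ether because the last ortho hydroxyl is held in a hydrogen bond to the formyl group and is the least nucleophilic.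

Step 8
Reactants: 11 2,4-bis(benzyloxy)-6-hydroxybenzaldehyde
Product: 12 3,5-bis(benzyloxy)-2-ethenylphenol
Conditions: Ph3PCH3Br, KOtBu (excess), THF, 0 °C to rt; pH 7 work-up; used without storage
Reagents that add atoms: methyltriphenylphosphonium bromide, C[P+](c1ccccc1)(c1ccccc1)c1ccccc1.[Br-]
Why: Wittig methylenation of a salicylaldehyde proceeds on the phenoxide when excess ylide is used and gives the ortho-vinylphenol directly.

Step 9
Reactants: 9 bis(methyl carbonate); 12 3,5-bis(benzyloxy)-2-ethenylphenol (2 equiv)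
Product: 13 tetraene 4,4',5,5',6-pentakis(benzyloxy)-2,2'-bis{(1S)-1-[3,5-bis(benzyloxy)-2-ethenylphenoxy]prop-2-en-1-yl}biphenyl
Conditions: 12, NaH, THF, 0 °C; then 9, [Ir(cod)Cl]2 (cat.), (Sa,Sc,Sc)-O,O'-(1,1'-binaphthalene-2,2'-diyl) N,N-bis(1-phenylethyl)phosphoramidite (cat., activated with n-PrNH2), THF, 50 °C
Reagents that add atoms: none
Why: Iridium-catalysed asymmetric allylic etherification, in which each carbonate ionises to an allyliridium species that the aryloxide attacks at the aryl-bearing terminus, so that the branched ether forms and the chiral cyclometalated iridium phosphoramidite fixes the face at each new C2 centre independently of the other arm; the ligand antipode named is the one expected to give S (to be confirmed on cinnamyl methyl carbonate), the centre that becomes 2R of the flavan once C3 carries oxygen.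

Step 10
Reactants: 13 tetraene
Product: 14 bis(2H-chromene) (2S)-5,7-bis(benzyloxy)-2-{4,5-bis(benzyloxy)-2-[2,3,4-tris(benzyloxy)-6-((2S)-5,7-bis(benzyloxy)-2H-chromen-2-yl)phenyl]phenyl}-2H-chromene
Conditions: second-generation Grubbs catalyst RuCl2(=CHPh)(H2IMes)(PCy3) (10 mol %), 1,4-benzoquinone (20 mol %), CH2Cl2 (0.003 M), 40 °C, dark
Reagents that add atoms: none
Why: A ruthenium alkylidene forms at each unhindered C3 vinyl group, adds [2+2] to the ortho vinyl group on ring A of the same arm, and the ruthenacyclobutane collapses to the C3=C4 double bond with loss of ethene, once on each arm. The closest known reaction type is the ring-closing metathesis of allyl 2-vinylaryl ethers to 2H-chromenes. Each pyran ring closes as a six-membered ring by intramolecular olefin metathesis of a 1,7-diene whose C8a=C4a arene bond holds the two alkenes cis and close. No stereocentre is formed; the two C2 centres are not touched by the neutral catalyst, and mild temperature and exclusion of light guard the 2-aryl-2H-chromenes against electrocyclic ring opening. The step needs closure within each arm in preference to metathesis between the two arms (an eight-membered ring across the biaryl) or between molecules, which the ortho arrangement and high dilution should secure, and 1,4-benzoquinone suppresses ruthenium hydride migration of the allylic ether double bonds.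

Step 11
Reactants: 14 bis(2H-chromene)
Product: 16 (2R,3S,2'R,3'S)-octa-O-benzyl bis(2,3-trans-flavan-3-ol), via bis(3-boryl)flavan adduct 15 (not isolated)
Conditions: BH3·THF, THF, 0 °C to rt; then aq. NaOH, H2O2, 0 °C
Reagents that add atoms: borane–tetrahydrofuran, B.C1CCOC1 (boron of intermediate 15); hydrogen peroxide, OO (hydroxyl oxygen of 16)
Why: Hydroboration–oxidation of a flav-3-ene places boron at C3 (hydride at the benzylic C4, away from the allylic oxygen) on the face anti to the C2 aryl group, and oxidation with retention gives the 2,3-trans alcohol; the C2 descriptor changes from S to R only because C3 gains priority.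

Step 12
Reactants: 16 bis(2,3-trans-flavan-3-ol)
Product: 17 (2R,2'R)-octa-O-benzyl bis(flavan-3-one)
Conditions: Dess–Martin periodinane, wet CH2Cl2, rt
Reagents that add atoms: none
Why: Dess–Martin oxidation of the secondary alcohols under near-neutral conditions should give the C3 ketones without epimerising the adjacent benzylic C2 centres, as in the known oxidation of benzylated catechin.

Step 13
Reactants: 17 bis(flavan-3-one)
Product: 18 (2R,3R,2'R,3'R)-octa-O-benzyl degalloyl theasinensin F
Conditions: LiBH(sBu)3, LiBr, THF, −78 °C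
Reagents that add atoms: none
Why: The bulky trialkylborohydride should attack each C3 carbonyl from the face opposite the C2 aryl group, which places the new hydroxyl cis to the aryl group (2,3-cis, 3R), as in the conversion of catechin-type ketones into epicatechin-type alcohols.

Step 14
Reactants: 18 octa-O-benzyl degalloyl theasinensin F
Product: 19 degalloyl theasinensin F
Conditions: H2 (1 atm), Pd(OH)2 on carbon, THF/MeOH, rt; filtration and concentration under argon
Reagents that add atoms: none
Why: Hydrogenolysis should cleave the eight aryl benzyl ethers, while the cyclic C2–O1 ether and the secondary alcohols persist under neutral conditions at atmospheric pressure, as in the deprotection of benzylated catechins.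

Compound list
1 | 3,4-bis(benzyloxy)benzaldehyde | O=Cc1ccc(OCc2ccccc2)c(OCc2ccccc2)c1 | starting material
2 | 2-bromo-4,5-bis(benzyloxy)benzaldehyde | O=Cc1cc(OCc2ccccc2)c(OCc2ccccc2)cc1Br | intermediate
3 | 3,4,5-tris(benzyloxy)benzaldehyde | O=Cc1cc(OCc2ccccc2)c(OCc2ccccc2)c(OCc2ccccc2)c1 | starting material
4 | 2-bromo-3,4,5-tris(benzyloxy)benzaldehyde | O=Cc1cc(OCc2ccccc2)c(OCc2ccccc2)c(OCc2ccccc2)c1Br | intermediate
5 | 4,5-bis(benzyloxy)-2-(4,4,5,5-tetramethyl-1,3,2-dioxaborolan-2-yl)benzaldehyde | O=Cc1cc(OCc2ccccc2)c(OCc2ccccc2)cc1B1OC(C)(C)C(C)(C)O1 | intermediate (not isolated)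
6 | 4,4',5,5',6-pentakis(benzyloxy)biphenyl-2,2'-dicarbaldehyde | O=Cc1cc(OCc2ccccc2)c(OCc2ccccc2)cc1-c1c(C=O)cc(OCc2ccccc2)c(OCc2ccccc2)c1OCc1ccccc1 | intermediate
7 | diethyl (2E,2'E)-3,3'-[4,4',5,5',6-pentakis(benzyloxy)biphenyl-2,2'-diyl]bis(prop-2-enoate) | CCOC(=O)/C=C/c1cc(OCc2ccccc2)c(OCc2ccccc2)cc1-c1c(/C=C/C(=O)OCC)cc(OCc2ccccc2)c(OCc2ccccc2)c1OCc1ccccc1 | intermediate
8 | (2E,2'E)-3,3'-[4,4',5,5',6-pentakis(benzyloxy)biphenyl-2,2'-diyl]bis(prop-2-en-1-ol) | OC/C=C/c1cc(OCc2ccccc2)c(OCc2ccccc2)cc1-c1c(/C=C/CO)cc(OCc2ccccc2)c(OCc2ccccc2)c1OCc1ccccc1 | intermediate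
9 | bis(methyl carbonate) of 8 | COC(=O)OC/C=C/c1cc(OCc2ccccc2)c(OCc2ccccc2)cc1-c1c(/C=C/COC(=O)OC)cc(OCc2ccccc2)c(OCc2ccccc2)c1OCc1ccccc1 | intermediate
10 | 2,4,6-trihydroxybenzaldehyde | O=Cc1c(O)cc(O)cc1O | starting material
11 | 2,4-bis(benzyloxy)-6-hydroxybenzaldehyde | O=Cc1c(O)cc(OCc2ccccc2)cc1OCc1ccccc1 | intermediate
12 | 3,5-bis(benzyloxy)-2-ethenylphenol | C=Cc1c(O)cc(OCc2ccccc2)cc1OCc1ccccc1 | intermediate
13 | tetraene, 4,4',5,5',6-pentakis(benzyloxy)-2,2'-bis{(1S)-1-[3,5-bis(benzyloxy)-2-ethenylphenoxy]prop-2-en-1-yl}biphenyl | C=Cc1c(OCc2ccccc2)cc(OCc2ccccc2)cc1O[C@H](c1cc(OCc2ccccc2)c(OCc2ccccc2)cc1-c1c([C@H](C=C)Oc2cc(OCc3ccccc3)cc(OCc3ccccc3)c2C=C)cc(OCc2ccccc2)c(OCc2ccccc2)c1OCc1ccccc1)C=C | intermediate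
14 | (2S,2'S)-octa-O-benzyl bis(2H-chromene), both rings C closed with C3=C4 | c1ccccc1COc1cc(OCc2ccccc2)c2c(c1)O[C@H](c1cc(OCc3ccccc3)c(OCc3ccccc3)cc1-c1c([C@H]3Oc4cc(OCc5ccccc5)cc(OCc5ccccc5)c4C=C3)cc(OCc3ccccc3)c(OCc3ccccc3)c1OCc1ccccc1)C=C2 | intermediate
15 | bis(3-boryl)flavan adduct, boron at each C3 trans to the C2 aryl group, drawn as the monoalkylborane | c1ccccc1COc1cc(OCc2ccccc2)c2c(c1)O[C@H](c1cc(OCc3ccccc3)c(OCc3ccccc3)cc1-c1c([C@H]3Oc4cc(OCc5ccccc5)cc(OCc5ccccc5)c4C[C@@H]3B)cc(OCc3ccccc3)c(OCc3ccccc3)c1OCc1ccccc1)[C@@H](B)C2 | intermediate (not isolated)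
16 | (2R,3S,2'R,3'S)-octa-O-benzyl bis(2,3-trans-flavan-3-ol) | c1ccccc1COc1cc(OCc2ccccc2)c2c(c1)O[C@H](c1cc(OCc3ccccc3)c(OCc3ccccc3)cc1-c1c([C@H]3Oc4cc(OCc5ccccc5)cc(OCc5ccccc5)c4C[C@@H]3O)cc(OCc3ccccc3)c(OCc3ccccc3)c1OCc1ccccc1)[C@@H](O)C2 | intermediate
17 | (2R,2'R)-octa-O-benzyl bis(flavan-3-one) | c1ccccc1COc1cc(OCc2ccccc2)c2c(c1)O[C@H](c1cc(OCc3ccccc3)c(OCc3ccccc3)cc1-c1c([C@H]3Oc4cc(OCc5ccccc5)cc(OCc5ccccc5)c4CC3=O)cc(OCc3ccccc3)c(OCc3ccccc3)c1OCc1ccccc1)C(=O)C2 | intermediate
18 | (2R,3R,2'R,3'R)-octa-O-benzyl degalloyl theasinensin F | c1ccccc1COc1cc(OCc2ccccc2)c2c(c1)O[C@H](c1cc(OCc3ccccc3)c(OCc3ccccc3)cc1-c1c([C@H]3Oc4cc(OCc5ccccc5)cc(OCc5ccccc5)c4C[C@H]3O)cc(OCc3ccccc3)c(OCc3ccccc3)c1OCc1ccccc1)[C@H](O)C2 | intermediate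
19 | degalloyl theasinensin F | Oc1cc(O)c2c(c1)O[C@H](c1cc(O)c(O)cc1-c1c([C@H]3Oc4cc(O)cc(O)c4C[C@H]3O)cc(O)c(O)c1O)[C@H](O)C2 | target

Total step count: 14. Longest linear sequence: 11 steps (steps 1, 3, 4, 5, 6, 9, 10, 11, 12, 13, 14).

Steps most likely to fail

Step 9. The bulky ortho-aryl group on each cinnamyl unit may slow ionisation and erode the branched-to-linear selectivity and the facial control of the iridium catalyst, and both arms must react cleanly. The fallback sets out from 8 and returns at 13. A twofold Sharpless asymmetric epoxidation of 8 (Ti(OiPr)4, L-(+)-diisopropyl tartrate, tBuOOH, 4 Å sieves, CH2Cl2, −20 °C) should give the bis[(2S,3S)-2,3-epoxy alcohol] F1. The sodium phenoxide of 12 (aq. NaOH, dioxane, 70 °C) should then open each epoxide at the benzylic carbon by SN2 with inversion, giving the bis(3-aryloxypropane-1,2-diol) F2, which already has the C2 configuration of the route. Garegg–Samuelsson deoxygenation (PPh3, I2, imidazole, toluene, 80 °C) should turn each terminal 1,2-diol into the vinyl group of 13.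

Step 10. The ring-A styrenes are flanked by two oxygen substituents, so ring closure may be slow, which would leave room for metathesis between the two arms, oligomerisation or double-bond migration of the allylic ethers. The fallback sets out from 13 and returns at 14. Lemieux–Johnson cleavage of the four vinyl groups (OsO4 cat., NaIO4, 2,6-lutidine, dioxane/H2O, 0 °C) should give the tetra-aldehyde F3, which is used at once without chromatography because C2–H is then alpha to a formyl group. A twofold intramolecular McMurry coupling (TiCl3(DME)1.5, Zn–Cu couple, DME, slow addition, reflux) should join each ring-A formyl carbon (C4) to the neighbouring C3 formyl carbon, so that the C3=C4 bonds of 14 arise by carbonyl–carbonyl instead of olefin–olefin coupling.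

Step 8. The electron-rich ortho-vinylphenol may oligomerise through acid- or radical-induced pathways during isolation or before it is consumed in step 9. The fallback sets out from 11 (with 9) and returns at 13. The sodium phenoxide of 11 is used as the nucleophile in the iridium-catalysed etherification of 9 under the conditions of step 9 to give the bis(ether) dialdehyde F4. A twofold Wittig methylenation (Ph3PCH3Br, KOtBu, THF, 0 °C) of the two ring-A formyl groups should then give 13, so that no free vinylphenol is handled.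

Further compounds
F1 | step 9 | bis[(2S,3S)-2,3-epoxy alcohol], [(2S,3S)-3-{4,5-bis(benzyloxy)-2-[2,3,4-tris(benzyloxy)-6-((2S,3S)-3-(hydroxymethyl)oxiran-2-yl)phenyl]phenyl}oxiran-2-yl]methanol | OC[C@@H]1O[C@H]1c1cc(OCc2ccccc2)c(OCc2ccccc2)cc1-c1c([C@H]2[C@H](CO)O2)cc(OCc2ccccc2)c(OCc2ccccc2)c1OCc1ccccc1
F2 | step 9 | bis(3-aryloxypropane-1,2-diol), each arm a (2S,3R)-3-aryl-3-[3,5-bis(benzyloxy)-2-ethenylphenoxy]propane-1,2-diol | C=Cc1c(OCc2ccccc2)cc(OCc2ccccc2)cc1O[C@H](c1cc(OCc2ccccc2)c(OCc2ccccc2)cc1-c1c([C@H]([C@@H](O)CO)Oc2cc(OCc3ccccc3)cc(OCc3ccccc3)c2C=C)cc(OCc2ccccc2)c(OCc2ccccc2)c1OCc1ccccc1)[C@@H](O)CO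
F3 | step 10 | tetra-aldehyde, 13 with a formyl group in place of each of the four vinyl groups | O=Cc1c(OCc2ccccc2)cc(OCc2ccccc2)cc1O[C@H](c1cc(OCc2ccccc2)c(OCc2ccccc2)cc1-c1c([C@H](C=O)Oc2cc(OCc3ccccc3)cc(OCc3ccccc3)c2C=O)cc(OCc2ccccc2)c(OCc2ccccc2)c1OCc1ccccc1)C=O
F4 | step 8 | bis(ether) dialdehyde, 13 with a formyl group in place of each ring-A vinyl group | O=Cc1c(OCc2ccccc2)cc(OCc2ccccc2)cc1O[C@H](c1cc(OCc2ccccc2)c(OCc2ccccc2)cc1-c1c([C@H](C=C)Oc2cc(OCc3ccccc3)cc(OCc3ccccc3)c2C=O)cc(OCc2ccccc2)c(OCc2ccccc2)c1OCc1ccccc1)C=C
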